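**Retrosynthetic overview**
1. Enabling feature: the five-membered lactone ring O–C19(=O)–C17(CH3)=C8–C7(=C6) is a hydrolysed 2-ethoxyfuran. C19 and C7 (next to the ring oxygen) map onto C5 and C2 of a 5-ethoxyoxazole; C17 (with its methyl) and C8 (with the C9 methylene) map onto a but-2-ynyl triple bond. C5 carries no hydrogen, so a leaving group on C6 can only unravel to the C6=C7 enol lactone.
2. Key disconnection: C19–C17 and C8–C7, made together by an intramolecular oxazole–alkyne Diels–Alder/retro-Diels–Alder reaction (acetonitrile extruded) that closes the ten-membered carbocycle and the oxygen ring at once; acid work-up in the same pot gives the target.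
3. The oxazole arm comes from a C6 aldehyde by a Passerini reaction (C6–C7 bond, C6 acetate and N-acylalanine ester in one step) and cyclodehydration.
4. The but-2-ynyl arm on C10 comes from a Claisen rearrangement of a C12 allylic alcohol; the C14 acetate from the carvone isopropenyl group (Criegee rearrangement); the quaternary C1 by methylation of a β-diketone built from (S)-carvone and a C2–C6 aldehyde made from (R)-2-methylglycidol.
5. Ring order: cyclohexene ring (chiral pool) first, oxazole (temporary ring) second, ten-membered ring and furan/butenolide ring together in the last step.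

Key step: step 21

Remark on the chemistry: locants are those of the briarane skeleton (C1 quaternary ring carbon with methyl C15; C2 isovalerate carbon; C5 carbinol carbon; C6=C7 enol ether; C7, C8, C17, C19 lactone carbons; C9 methylene; C10 ring CH; C11=C12; C14 acetate carbon). Centres that a later step destroys (C10 in 14 and 15, C6 in 25 to 28, the amino-ester carbon of 25, the bridgeheads of 27) should form as mixtures and are drawn without configuration.

**Step 1**
Reactants: 1 (R)-2-methylglycidol
Product: 2 (2S)-2-methylhex-5-ene-1,2-diol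
Conditions: allylMgBr (2.5 equiv), CuI (10 mol %), THF, −30 to 0 °C; aq NH4Cl
Reagents that add atoms: allylmagnesium bromide, C=CC[Mg]Br
Why: Copper-catalysed Grignard opening of the epoxide (SN2) at the unhindered CH2 terminus, after the first equivalent has deprotonated the alcohol, so the tertiary C–O stereocentre of 1 passes unchanged into the future C5 carbinol.

**Step 2**
Reactants: 2 (2S)-2-methylhex-5-ene-1,2-diol
Product: 3 (4S)-4-(but-3-en-1-yl)-2,2,4-trimethyl-1,3-dioxolane
Conditions: 2,2-dimethoxypropane, PPTS (cat.), acetone, rt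
Reagents that add atoms: 2,2-dimethoxypropane, COC(C)(C)OC
Why: Acid-catalysed transketalisation (acetonide formation) ties the primary and tertiary hydroxyls into a dioxolane that should survive every step up to step 16.

**Step 3**
Reactants: 3 (4S)-4-(but-3-en-1-yl)-2,2,4-trimethyl-1,3-dioxolane
Product: 4 3-[(4S)-2,2,4-trimethyl-1,3-dioxolan-4-yl]propanal
Conditions: O3, CH2Cl2, −78 °C; then PPh3, −78 °C to rt
Reagents that add atoms: ozone, [O-][O+]=O
Why: Ozonolysis with reductive work-up cleaves the only alkene to the aldehyde that becomes C2.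

**Step 4**
Reactants: 5 (S)-(+)-carvone; 4 3-[(4S)-2,2,4-trimethyl-1,3-dioxolan-4-yl]propanal
Product: 6 aldol adduct (carvone carrying the 1-hydroxy-3-dioxolanylpropyl chain on C1, diastereomer mixture)
Conditions: LDA, THF, −78 °C; then 4, −78 °C; aq NH4Cl
Reagents that add atoms: none
Why: Kinetic deprotonation of carvone at the α′ carbon and aldol addition form the C1–C2 bond; the diastereomer mixture is irrelevant because C2 is oxidised in step 5 and C1 is set anew in step 6.

**Step 5**
Reactants: 6 aldol adduct
Product: 7 β-diketone (C2 ketone, C10 enone; keto–enol mixture)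
Conditions: Dess–Martin periodinane, NaHCO3, CH2Cl2, 0 °C to rt
Reagents that add atoms: none
Why: Dess–Martin oxidation should convert the aldol into the β-diketone under conditions too mild for retro-aldol cleavage.

**Step 6**
Reactants: 7 β-diketone
Product: 8 C1-methylated β-diketone (C15 methyl trans, acyl chain cis to the C14 isopropenyl group)
Conditions: K2CO3, MeI, acetone, 45 °C
Reagents that add atoms: iodomethane, CI
Why: C-alkylation of the β-diketone enolate; iodomethane should attack the planar enolate anti to the neighbouring isopropenyl group on C14, which sets the quaternary C1 with methyl trans and the acyl chain cis to that group.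

**Step 7**
Reactants: 8 C1-methylated β-diketone
Product: 9 (2S)-β-hydroxy ketone
Conditions: Zn(BH4)2, Et2O, −30 °C; aq NH4Cl
Reagents that add atoms: none
Why: Chelation-controlled reduction: zinc bridges the two carbonyl oxygens and hydride should enter the more electrophilic, non-conjugated C2 carbonyl from the face of the small C1 methyl (away from the C14 ring flank), giving the 2S alcohol, while the hindered cross-conjugated enone carbonyl reacts more slowly.

**Step 8**
Reactants: 9 (2S)-β-hydroxy ketone
Product: 10 C2 isovalerate of the enone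
Conditions: isovaleric anhydride, DMAP, Et3N, CH2Cl2, 40 °C
Reagents that add atoms: 3-methylbutanoic anhydride, CC(C)CC(=O)OC(=O)CC(C)C
Why: DMAP-catalysed acylation installs the isovalerate of the target and at the same time blocks retro-aldol cleavage of the β-hydroxy ketone.

**Step 9**
Reactants: 10 C2 isovalerate of the enone
Product: 11 11,12-epoxy ketone (oxirane trans to the C14 isopropenyl group)
Conditions: 30% H2O2, NaOH (0.3 equiv), MeOH, 0 °C
Reagents that add atoms: hydrogen peroxide, OO
Why: Weitz–Scheffer nucleophilic epoxidation; hydroperoxide should add to C12 anti to the C14 isopropenyl group and the C2 chain (as with carvone itself), placing the oxirane oxygen trans to the C14 substituent, while the electron-rich isopropenyl alkene is not attacked.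

**Step 10**
Reactants: 11 11,12-epoxy ketone
Product: 13 C14 acetate of the epoxy ketone, via methoxy hydroperoxide 12 (not isolated)
Conditions: O3, CH2Cl2/MeOH (4:1), NaHCO3, −78 °C; then Ac2O, Et3N, DMAP (cat.), CH2Cl2, 0 to 40 °C
Reagents that add atoms: ozone, [O-][O+]=O; methanol, CO
Why: Ozonolysis in methanol gives the α-methoxy hydroperoxide, whose O-acetylation triggers the Criegee rearrangement (C14 migrates to oxygen with retention, the dialkoxycarbenium ion is demethylated by acetate), so the isopropenyl group becomes the C14 acetate of the target at a stage where no other alkene is present.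

**Step 11**
Reactants: 13 C14 acetate of the epoxy ketone
Product: 14 C10 epoxy alcohol (C10 epimers)
Conditions: NaBH4, CeCl3·7H2O, MeOH, −40 to 0 °C
Reagents that add atoms: none
Why: Luche-type borohydride reduction of the activated α,β-epoxy ketone leaves both esters intact; the new C10 centre is lost in step 13.

**Step 12**
Reactants: 14 C10 epoxy alcohol
Product: 15 C10 O-(imidazol-1-ylthiocarbonyl) epoxy alcohol
Conditions: 1,1'-thiocarbonyldiimidazole, DMAP (0.2 equiv), 1,2-dichloroethane, 70 °C
Reagents that add atoms: 1,1'-thiocarbonyldiimidazole, S=C(n1ccnc1)n1ccnc1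
Why: Thioacylation of the C10 hydroxyl gives the Barton–McCombie radical precursor without touching the esters or the epoxide.

**Step 13**
Reactants: 15 C10 O-(imidazol-1-ylthiocarbonyl) epoxy alcohol
Product: 16 (12S)-allylic alcohol (C10=C11, hydroxyl trans to the C14 acetate)
Conditions: Bu3SnH, AIBN (cat.), toluene, 90 °C
Reagents that add atoms: none
Why: Barton–McCombie-type radical generation at C10 followed by β-scission of the adjacent oxirane C11–O bond gives the C10=C11 alkene and a C12 alkoxy radical that the stannane reduces, so the carbinol keeps the configuration set in step 9.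

**Step 14**
Reactants: 16 (12S)-allylic alcohol
Product: 18 C10 (2-oxoethyl) aldehyde with C11=C12, via allyl vinyl ether 17 (not isolated)
Conditions: ethyl vinyl ether (solvent), Hg(OAc)2 (0.3 equiv), 35 °C; concentrate; toluene, 150 °C (sealed tube)
Reagents that add atoms: ethyl vinyl ether, C=COCC
Why: Mercury-catalysed vinyl transfer then Claisen rearrangement ([3,3]); the chair-like transition state should pass the C12–O configuration suprafacially to C10, so the CH2CHO arm arrives on the face that carried the oxygen (trans to the C2 chain, cis to the C15 methyl) and the alkene moves to C11=C12.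

**Step 15**
Reactants: 18 C10 (2-oxoethyl) aldehyde
Product: 20 but-2-ynyl compound, via vinyl iodide 19 (not isolated)
Conditions: Ph3P=C(I)CH3 (from EtPPh3I, n-BuLi, I2, then NaHMDS), THF, −78 °C; then NaHMDS (1.5 equiv), −78 to −30 °C
Reagents that add atoms: (1-iodoethylidene)triphenylphosphorane, CC(I)=P(c1ccccc1)(c1ccccc1)c1ccccc1
Why: Wittig olefination with the α-iodo ylide (Stork–Zhao type) should give the (Z)-2-iodoalkene, in which hydrogen and iodine are anti-periplanar, so NaHMDS eliminates HI to the methyl alkyne; the two hindered esters should tolerate the base at low temperature.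

**Step 16**
Reactants: 20 but-2-ynyl compound (acetonide)
Product: 21 5,6-diol
Conditions: AcOH/H2O/THF (3:1:1), 45 °C
Reagents that add atoms: none
Why: Acid hydrolysis of the acetonide; esters, alkene and alkyne are stable to aqueous acetic acid.

**Step 17**
Reactants: 21 5,6-diol
Product: 22 5,6-bis(triethylsilyl) ether
Conditions: TESOTf (2.5 equiv), 2,6-lutidine, CH2Cl2, −78 to 0 °C
Reagents that add atoms: triethylsilyl trifluoromethanesulfonate, CC[Si](CC)(CC)OS(=O)(=O)C(F)(F)F
Why: Silyl triflate silylation of both hydroxyls; the tertiary TES ether keeps the C5 hydroxyl masked until the last step.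

**Step 18**
Reactants: 22 5,6-bis(triethylsilyl) ether
Product: 23 C6 aldehyde (5-O-TES)
Conditions: (COCl)2, DMSO, CH2Cl2, −78 to −40 °C; then Et3N, −78 to 0 °C
Reagents that add atoms: none
Why: Swern oxidation; the chlorosulfonium salt should cleave the unhindered primary TES ether and oxidise it in the same pot, while the tertiary TES ether is untouched, and the aldehyde has no α-hydrogen.

**Step 19**
Reactants: 23 C6 aldehyde (5-O-TES); 24 ethyl 2-isocyanopropanoate (racemic)
Product: 25 Passerini adduct (C6 acetate, C7 amide of alanine ethyl ester)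
Conditions: AcOH (1.5 equiv), CH2Cl2 (1 M), rt
Reagents that add atoms: acetic acid, CC(=O)O
Why: Passerini three-component reaction (α-addition of aldehyde and acid to the isocyanide, then Mumm-type acyl shift) forms the C6–C7 bond, puts an acetate leaving group on C6 and delivers the N-acylalanine ester in one step; both new stereocentres are lost later.

**Step 20**
Reactants: 25 Passerini adduct
Product: 26 2-substituted 5-ethoxy-4-methyloxazole
Conditions: PPh3, C2Cl6, Et3N, CH2Cl2, 0 °C to rt
Reagents that add atoms: none
Why: Cyclodehydration of the N-acyl α-amino ester (Robinson–Gabriel type) with the chlorophosphonium reagent should give the 5-ethoxy-4-methyloxazole, the amino-ester carbon becoming sp2.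

**Step 21**
Reactants: 26 2-substituted 5-ethoxy-4-methyloxazole
Product: 29 target (CNP0208239.1), via cycloadduct 27 (not isolated), via ethoxyfuran 28 (not isolated)
Conditions: o-dichlorobenzene (0.5 mM), 2,6-lutidine (0.2 equiv), 180 °C (sealed); evaporate; then HF·pyridine, THF/H2O (10:1), 0 °C to rt
Reagents that add atoms: water, O
Why: Proposed new method: the electron-rich 5-ethoxyoxazole (diene C7=N–C=C19) should add across the tethered but-2-ynyl triple bond in an intramolecular [4+2] cycloaddition to the 7-oxa-2-azanorbornadiene 27, which loses acetonitrile by retro-[4+2] to the 2-ethoxyfuran 28; on the acid work-up the furfuryl C6 acetate ionises, water adds at C19, ethanol is lost and the TES ether is cleaved to give 29. The closest known reaction type is the intramolecular oxazole–alkyne Diels–Alder/retro-Diels–Alder furan synthesis (Kondrat'eva-type cycloaddition, established for annulated 2-alkoxyfurans and butenolides through five- and six-membered ring closures), together with macrocyclic intramolecular Diels–Alder closures of ten- and eleven-membered carbocycles; new here is the ten-membered closure with an unactivated alkyne. The ten-membered carbocycle closes in the fused (type 1) mode through the C7–C8 bond, the eight-atom tether joining the diene terminus C7 to the dienophile carbon C8, and the oxygen ring arises by exchange of the N=C(CH3) unit for C8=C17 (new C19–C17 bond), the nitrile loss making the cycloaddition irreversible. No stereocentre is created: the bridgeheads of 27 vanish on cycloreversion, C6 becomes sp2, and the C6=C7 geometry (C5 cis to C8) is fixed by the ring under reversible ionisation, C5 having no hydrogen to lose. The step needs ring closure to beat bimolecular addition and alkyne to beat alkene: dilution to 0.5 mM suppresses the bimolecular path (which unactivated alkynes hardly follow), the tether dictates the regiochemistry (C7 to C8, C19 to the methyl-bearing C17), the trans arms on C1/C10 and the quaternary C1 and C5 pre-organise the chain, and only the alkyne adduct can aromatise by nitrile loss.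

**Compound list**
1 | (R)-2-methylglycidol, (2R)-(2-methyloxiran-2-yl)methanol | OC[C@@]1(C)OC1 | starting material
2 | (2S)-2-methylhex-5-ene-1,2-diol | OC[C@@](C)(O)CCC=C | intermediate
3 | (4S)-4-(but-3-en-1-yl)-2,2,4-trimethyl-1,3-dioxolane | C=CCC[C@@]1(C)COC(C)(C)O1 | intermediate
4 | 3-[(4S)-2,2,4-trimethyl-1,3-dioxolan-4-yl]propanal | O=CCC[C@@]1(C)COC(C)(C)O1 | intermediate
5 | (S)-(+)-carvone, (5S)-2-methyl-5-(prop-1-en-2-yl)cyclohex-2-en-1-one | CC(=C)[C@H]1CC=C(C)C(=O)C1 | starting material
6 | aldol adduct: carvone with a 1-hydroxy-3-[(4S)-dioxolanyl]propyl chain on C1 (mixture at C1 and C2) | CC(=C)[C@H]1CC=C(C)C(=O)C1C(O)CC[C@@]2(C)COC(C)(C)O2 | intermediate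
7 | β-diketone: C2 ketone, C10 enone (keto–enol mixture, C1 not fixed) | CC(=C)[C@H]1CC=C(C)C(=O)C1C(=O)CC[C@@]2(C)COC(C)(C)O2 | intermediate
8 | C1-methylated β-diketone: C15 methyl trans, acyl chain cis to the C14 isopropenyl group | CC(=C)[C@H]1CC=C(C)C(=O)[C@@]1(C)C(=O)CC[C@@]2(C)COC(C)(C)O2 | intermediate
9 | (2S)-β-hydroxy ketone | CC(=C)[C@H]1CC=C(C)C(=O)[C@@]1(C)[C@@H](O)CC[C@@]2(C)COC(C)(C)O2 | intermediate
10 | (2S)-isovalerate (3-methylbutanoate) of the enone | CC(=C)[C@H]1CC=C(C)C(=O)[C@@]1(C)[C@@H](OC(=O)CC(C)C)CC[C@@]2(C)COC(C)(C)O2 | intermediate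
11 | 11,12-epoxy ketone, oxirane trans to the C14 isopropenyl group | CC(=C)[C@H]1C[C@@H]2O[C@]2(C)C(=O)[C@@]1(C)[C@@H](OC(=O)CC(C)C)CC[C@@]3(C)COC(C)(C)O3 | intermediate
12 | α-methoxy hydroperoxide from the isopropenyl group | COC(C)(OO)[C@H]1C[C@@H]2O[C@]2(C)C(=O)[C@@]1(C)[C@@H](OC(=O)CC(C)C)CC[C@@]3(C)COC(C)(C)O3 | intermediate (not isolated)
13 | (14S)-acetate of the epoxy ketone | CC(=O)O[C@H]1C[C@@H]2O[C@]2(C)C(=O)[C@@]1(C)[C@@H](OC(=O)CC(C)C)CC[C@@]3(C)COC(C)(C)O3 | intermediate
14 | C10 epoxy alcohol (C10 epimers) | CC(=O)O[C@H]1C[C@@H]2O[C@]2(C)C(O)[C@@]1(C)[C@@H](OC(=O)CC(C)C)CC[C@@]3(C)COC(C)(C)O3 | intermediate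
15 | C10 O-(imidazol-1-ylthiocarbonyl) epoxy alcohol | CC(=O)O[C@H]1C[C@@H]2O[C@]2(C)C(OC(=S)n3ccnc3)[C@@]1(C)[C@@H](OC(=O)CC(C)C)CC[C@@]4(C)COC(C)(C)O4 | intermediate
16 | (12S)-allylic alcohol, C10=C11, hydroxyl trans to the C14 acetate | CC(=O)O[C@H]1C[C@H](O)C(C)=C[C@@]1(C)[C@@H](OC(=O)CC(C)C)CC[C@@]2(C)COC(C)(C)O2 | intermediate
17 | C12 vinyl ether of 16 | CC(=O)O[C@H]1C[C@H](OC=C)C(C)=C[C@@]1(C)[C@@H](OC(=O)CC(C)C)CC[C@@]2(C)COC(C)(C)O2 | intermediate (not isolated)
18 | (10S)-aldehyde: CH2CHO arm on C10 (cis to C15 methyl), C11=C12 | CC(=O)O[C@H]1CC=C(C)[C@H](CC=O)[C@@]1(C)[C@@H](OC(=O)CC(C)C)CC[C@@]2(C)COC(C)(C)O2 | intermediate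
19 | (Z)-2-iodobut-2-enyl compound | CC(=O)O[C@H]1CC=C(C)[C@H](C/C=C(/C)I)[C@@]1(C)[C@@H](OC(=O)CC(C)C)CC[C@@]2(C)COC(C)(C)O2 | intermediate (not isolated)
20 | but-2-ynyl compound (acetonide) | CC(=O)O[C@H]1CC=C(C)[C@H](CC#CC)[C@@]1(C)[C@@H](OC(=O)CC(C)C)CC[C@@]2(C)COC(C)(C)O2 | intermediate
21 | (5S)-5,6-diol | CC(=O)O[C@H]1CC=C(C)[C@H](CC#CC)[C@@]1(C)[C@@H](OC(=O)CC(C)C)CC[C@](C)(O)CO | intermediate
22 | 5,6-bis(triethylsilyl) ether | CC(=O)O[C@H]1CC=C(C)[C@H](CC#CC)[C@@]1(C)[C@@H](OC(=O)CC(C)C)CC[C@](C)(O[Si](CC)(CC)CC)CO[Si](CC)(CC)CC | intermediate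
23 | C6 aldehyde with 5-O-TES | CC(=O)O[C@H]1CC=C(C)[C@H](CC#CC)[C@@]1(C)[C@@H](OC(=O)CC(C)C)CC[C@](C)(O[Si](CC)(CC)CC)C=O | intermediate
24 | ethyl 2-isocyanopropanoate (racemic) | CCOC(=O)C(C)[N+]#[C-] | starting material
25 | Passerini adduct: C6 acetate, C7 amide of alanine ethyl ester | CC(=O)O[C@H]1CC=C(C)[C@H](CC#CC)[C@@]1(C)[C@@H](OC(=O)CC(C)C)CC[C@](C)(O[Si](CC)(CC)CC)C(OC(C)=O)C(=O)NC(C)C(=O)OCC | intermediate
26 | 5-ethoxy-4-methyloxazole attached through its C2 to C6 | CC(=O)O[C@H]1CC=C(C)[C@H](CC#CC)[C@@]1(C)[C@@H](OC(=O)CC(C)C)CC[C@](C)(O[Si](CC)(CC)CC)C(OC(C)=O)c1nc(C)c(OCC)o1 | intermediate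
27 | 7-oxa-2-azanorbornadiene cycloadduct fused to the ten-membered ring | CC(=O)O[C@H]1CC=C(C)[C@@H]2CC3=C(C)C4(OCC)OC3(N=C4C)C(OC(C)=O)[C@@](C)(O[Si](CC)(CC)CC)CC[C@H](OC(=O)CC(C)C)[C@@]12C | intermediate (not isolated)
28 | 2-ethoxyfuran macrocycle with 6-OAc and 5-OTES | CC(=O)O[C@H]1CC=C(C)[C@@H]2Cc3c(C)c(OCC)oc3C(OC(C)=O)[C@@](C)(O[Si](CC)(CC)CC)CC[C@H](OC(=O)CC(C)C)[C@@]12C | intermediate (not isolated)
29 | CNP0208239.1, (1S,2S,5S,10S,14S) in the numbering used here | CC(=O)O[C@H]1CC=C(C)[C@@H]2CC3=C(C)C(=O)O/C3=C/[C@@](C)(O)CC[C@H](OC(=O)CC(C)C)[C@@]12C | target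

**Step count**
Total: 21 steps. Longest linear sequence: 21 steps (1 to 29; 18 steps from carvone 5).

**Steps most likely to fail**

1. Step 21. What may go wrong: the ten-membered transition state is reached too slowly, so that thermal loss of acetic acid from C6 or oligomerisation overtakes ring closure. The fallback uses known reaction types only (butenolide first, ring closure by vinylogous aldol condensation) and sets out from aldehyde 18. Thiazolium-catalysed cross-acyloin hydroxymethylation with paraformaldehyde should give the α-hydroxy ketone F1. Wittig olefination–lactonisation with ethyl 2-(triphenylphosphoranylidene)propanoate (toluene, 110 °C) should give the 3-methyl-4-alkylbutenolide F2. Acetonide hydrolysis, bis-silylation and Swern oxidation as in steps 16 to 18 should give the diol F3, the bis-TES ether F4 and the aldehyde F5. A one-pot intramolecular vinylogous Mukaiyama aldol–elimination (TBSOTf, i-Pr2NEt, CH2Cl2, 1 mM; then DBU) should close the ten-membered ring at C6–C7 to the TES ether F6. HF·pyridine then removes the silyl group, and the fallback comes back to the route at 29.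

2. Step 12. What may go wrong: incomplete thioacylation of the doubly neopentylic C10 hydroxyl, with opening of the oxirane by imidazole on prolonged heating. The fallback sets out from epoxy ketone 13 and uses the Wharton transposition (hydrazine hydrate, AcOH, MeOH, 0 °C to rt). It engages the carbonyl carbon instead of the buried oxygen and fragments through an ionic vinyl diazene instead of a radical. It comes back to the route at 16, steps 11 to 13 being skipped (no new compound: F0).

3. Step 7. What may go wrong: poor facial discrimination at C2, or competing 1,2-reduction of the enone carbonyl inside the zinc chelate. The fallback sets out from 8 and replaces substrate (chelation) control by catalyst control: Corey–Bakshi–Shibata reduction with (R)-2-methyl-CBS-oxazaborolidine and catecholborane (toluene, −78 °C). The catalyst should tell the quaternary C1 from the C3 methylene and should not accept the enone carbonyl, which is flanked by two fully substituted carbons. It comes back to the route at 9 (no new compound: F0).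

**Further compounds**
F1 | step 21 | α-hydroxy ketone: CH2C(=O)CH2OH arm on C10, otherwise as 18 | CC(=O)O[C@H]1CC=C(C)[C@H](CC(=O)CO)[C@@]1(C)[C@@H](OC(=O)CC(C)C)CC[C@@]2(C)COC(C)(C)O2
F2 | step 21 | 3-methyl-4-alkylfuran-2(5H)-one (butenolide) with the acetonide | CC(=O)O[C@H]1CC=C(C)[C@H](CC2=C(C)C(=O)OC2)[C@@]1(C)[C@@H](OC(=O)CC(C)C)CC[C@@]3(C)COC(C)(C)O3
F3 | step 21 | butenolide 5,6-diol | CC(=O)O[C@H]1CC=C(C)[C@H](CC2=C(C)C(=O)OC2)[C@@]1(C)[C@@H](OC(=O)CC(C)C)CC[C@](C)(O)CO
F4 | step 21 | butenolide 5,6-bis(triethylsilyl) ether | CC(=O)O[C@H]1CC=C(C)[C@H](CC2=C(C)C(=O)OC2)[C@@]1(C)[C@@H](OC(=O)CC(C)C)CC[C@](C)(O[Si](CC)(CC)CC)CO[Si](CC)(CC)CC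
F5 | step 21 | butenolide C6 aldehyde with 5-O-TES | CC(=O)O[C@H]1CC=C(C)[C@H](CC2=C(C)C(=O)OC2)[C@@]1(C)[C@@H](OC(=O)CC(C)C)CC[C@](C)(O[Si](CC)(CC)CC)C=O
F6 | step 21 | 5-O-triethylsilyl ether of 29 | CC(=O)O[C@H]1CC=C(C)[C@@H]2CC3=C(C)C(=O)O/C3=C/[C@@](C)(O[Si](CC)(CC)CC)CC[C@H](OC(=O)CC(C)C)[C@@]12C
F0 | step 12 | none | none
F0 | step 7 | none | none
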